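The data were generated by integration for an exercise; scatter was added.

15 h is the time of reading for this flask, in which starting material in the first phase meets reagent that has to cross from the second phase, and each target takes one of each.

| flask | starting material | reagent in the second phase | remark | time | volume of the second phase over the first |
|---|---|---|---|---|---|
| midnight | 0.34 M | 0.20 M | run made earlier |  |  |
| spring | 0.34 M | 0.82 M | run made earlier |  |  |
| summer | 0.68 M | 0.408 M | run made earlier |  |  |
| flask | 0.34 M | 0.408 M |  | 15 h | 2.0 |

- midnight (time / h: target / %, starting material / %): 0.667: 3, 62; 1.33: 11, 41; 2.00: 11, 34; 3.00: 15, 26; 5.00: 23, 20; 10.0: 30, 17
- spring (time / h: target / %, starting material / %): 0.667: 15, 54; 1.33: 29, 28; 2.00: 39, 12; 3.00: 49, 8; 5.00: 59, 2; 10.0: 61, 0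
- summer (time / h: target / %, starting material / %): 2.00: 12, 31; 4.00: 22, 21; 5.00: 26, 15; 8.00: 33, 14; 10.0: 31, 17

(each reading ± 1.5 percentage points)

- percent here means starting material units held: one self-condensation product counts as two
- what is said of target includes product in the second phase
- in the second phase: reagent in the second phase, product in the second phase; everything else is in the first
- charges count per volume of the first phase; a concentration in a rate is the amount of a species over the volume of its own phase; every rate counts per litre of the first phase
- steps that have been proposed: target <-> product in the second phase; reagent in the reaction phase <-> reagent in the second phase; starting material + reagent in the reaction phase -> target; target -> over-reaction product; starting material <-> dormant form; 2 starting material -> self-condensation product; target -> decomposed product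
- the earlier runs hold the two phases in the same ratio of volumes as the flask asked about
- what has gone from starting material into another species counts as reacted, even if it can come back

- amount of target and product in the second phase together at 15 h, in percent of the starting material charged
- part of the starting material charged that has reacted at 15 h

I took the symmetric charge, one reagent per starting material, as the zero of my scale:

E = c(reagent in the second phase) / c(starting material)

The midnight run stood at 0.588, the summer run at 0.600, the spring run at 2.41 and this flask at 1.20. Below 1 the reagent is the limiting reagent by charge, so I divided target by what the charge allows:

return = target at the last reading / min(1, E)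

The midnight run gave a return 51.0%.

But the summer run held twice the starting material, and that might have broken the comparison. It did not: its return read 51.7%.

The spring run, above the zero, returned 61%, so the return is no constant. This flask lies between them, so I took the midpoint:

target ≈ 56.0%

Were 15 h enough? Early target was higher in the spring run than in the midnight run, 15% against 3%, roughly as the reagent charges go. Scaling the clock by reagent set this flask's reading beside 7.46 h of the spring run, a time between that run's readings of 59% and 61%. That scale was only an estimate, not a reading of this flask, so I kept the midpoint with the doubt still open.

The forecast stood below my figure: 49% target and 92% reacted, from “about 50% at 15 h”.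

The flask gave 53.6% target and 97.7% reacted.

    target ⇌ product in the second phase, rate k1*([target] - [product in the second phase]/K1) per volume of the first phase (partition coefficient = 1.80, kL = 1.00 h⁻¹)
    reagent in the reaction phase ⇌ reagent in the second phase, rate k2*([reagent in the reaction phase] - [reagent in the second phase]/K2) per volume of the first phase (partition coefficient = 0.420, kL = 0.140 h⁻¹)
    starting material + reagent in the reaction phase → target (k = 15.0 M⁻¹ h⁻¹)
    target → over-reaction product (k = 1.60 × 10⁻⁴ h⁻¹)
    starting material ⇌ dormant form (K = 2.20, k = 0.640 h⁻¹)
    2 starting material → self-condensation product (k = 0.0410 M⁻¹ h⁻¹)
    target → decomposed product (k = 0.190 h⁻¹)

This flask's own return was therefore 53.6%. The neighbouring flask, alike but charged with 0.58 M of starting material, stood below the zero at E = 0.703, so the same reckoning ran: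

target ≈ 53.6% × 0.703 = 37.7%

That neighbouring flask gave 38.4% target, with 90.4% reacted.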